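The readings are calculated on assumed constants; scatter was added.

The dawn flask is leaking. After its peak the target falls steadily, so before any remedy I want to know how fast it loses what it holds.

in all of them: enzyme 0.33 µM

| run | starting material | second substrate | remark | time |
|---|---|---|---|---|
| dawn | 0.050 M | 0.055 M | the very flask that is asked about, followed so far |  |
| winter | 0.075 M | 0.055 M | run made earlier |  |
| flask | 0.050 M | 0.0550 M |  | 2.5 d |

| run | time / h | target / % |
|---|---|---|
| dawn | 4.00 | 54.7 |
| dawn | 12.0 | 78.5 |
| dawn | 20.0 | 77.2 |
| dawn | 30.0 | 72.9 |
| dawn | 50.0 | 60.0 |
| dawn | 60.0 | 54.8 |
| winter | 0.333 | 5.4 |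
| winter | 0.500 | 8.9 |
| winter | 1.00 | 17.4 |
| winter | 1.50 | 23.0 |
| winter | 2.50 | 31.5 |
| winter | 4.00 | 44.7 |

(standard deviation of a reading: 1 percentage point)

* target, in percent of the starting material first charged, at 2.5 d
* the remedy with the largest gain of target, or "none" below 2 percentage points (Wednesday's / Monday's / Tuesday's / Thursday's / none)
* target present, with what was taken out counted in, in percent of the starting material first charged, after Monday's
* target present, with what was taken out counted in, in percent of the starting material first charged, after Tuesday's

- Wednesday's: change nothing and wait 30 h more
- Monday's: at 2.5 d add enzyme, 50.0% of the amount charged, then wait 30 h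
- Tuesday's: at 2.5 d take out 90% of the target then present, then wait 30 h
- Thursday's: at 2.5 d add second substrate, 50.0% of the amount charged, then wait 30 h

- what is taken out of target is counted as made
- on the list of suspects stand: starting material + enzyme <-> starting complex; ternary complex -> enzyme + target; second substrate + starting complex <-> ternary complex; target <-> isomer of the product
- additions bring no volume worth counting

The flask stands at 54.8% of the charge by its reading at 60.0 h, which is my value for now. I define the leak as the target lost per hour divided by the mean target over that stretch, replacing the curve by its mean: from 30.0 h to 60.0 h it reads 0.00945 h⁻¹. Over 30 h the mean keeps a fraction 75.2% and the exponential 75.3%, so the mean errs by 0.14 percentage points, and I reckon that waiting costs the dawn flask 14 points.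

Can more enzyme or second substrate repay that? Treating the early fall of starting material as second-order, as if the charges were equal, the first reading gives 0.302 h⁻¹ on fractions of the charge and leaves about 5.23% at 2.5 d, less than the wait costs, so I put Monday's near 41.2% plus part of that tail.

Does taking target out help? The 10.0% left behind leaks, while I let the same tail feed in 1.7 points, which gives 55.1%, a gain of 0.30 points, below 2 points, so my choice is none.

The forecast, a little apart in its figures, gives 55%, none, 42.5% and 56%, holding that “More enzyme or more second substrate can only recover that last 3%”.

The flask gives 54.7%, none, 40.4% and 54.6%, with a gain of −0.072 points for Tuesday's and −14 points for Wednesday's; my leak on 54.7% takes 14 points.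

    starting material + enzyme ⇌ starting complex (K = 16.0 L mol⁻¹, k = 3.97 × 10⁶ L mol⁻¹ h⁻¹)
    ternary complex → enzyme + target (k = 1.70 × 10⁵ h⁻¹)
    second substrate + starting complex ⇌ ternary complex (K = 16.0 L mol⁻¹, k = 1.02 × 10⁷ L mol⁻¹ h⁻¹)
    target ⇌ isomer of the product (K = 11.0, k = 0.0116 h⁻¹)

At 3.35 h starting material has a half-life of 0.76 h by its forward step into starting complex alone, against 54.8 h for the relaxation of target and isomer of the product by their step alone, a longer time. At 60.0 h the flask holds 54.7% target, 44.8% isomer of the product and 0.508% starting material, less than my tail of 5.23%, so my feed was too large and the nearness of my Tuesday's figure to the flask's is no check.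

In the neighbour with 0.12 M of starting material, second substrate is the limiting reagent and allows 45.8% of the charge; the dawn leak over 2.5 d, counted as if that were made at once, leaves 25.6% as target. That neighbour gives 24.3% target and 21.6% isomer of the product, with 0% of its second substrate left.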